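**Retrosynthetic overview**

- Locants: ring A = 3,5-dihydroxyphenoxy ring; ring B = pentaoxygenated ring (B1–O–ring A, B2 and B4 OH, B3 H, B5 and B6 the dioxin oxygens, B6 between B1 and B5); ring C = ring shared by dioxin and furan (C1–O–B6, C2 OH, C3 H, C4 furan O, C5–ring D, C6–O–B5); ring D = outer ring of the dibenzofuran.
- Last: BBr3 frees the seven hydroxyls; before it, a bystander bromine at C3 is removed by hydrogenolysis.
- Key disconnections: the dioxin bond O(B6)–C1 (copper-catalysed aryl ether closure at C1–Br) and the furan bond O(C4)–ring D (fluoride displacement), both made in one flask from an open chain of the four benzene rings; the dioxin closes first, the furan second.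
- Feature that makes this possible: the B6 oxygen lies 1,6 to C1 across the B5–O–C6 ether and the C4 oxygen lies 1,5 to the fluorine-bearing carbon of ring D across the C5–ring D bond, while C5 is fully substituted, so each oxygen has only one carbon within reach.
- Precursor: ring B takes its two aryloxy groups by SNAr ortho to one formyl group, which Baeyer–Villiger oxidation then turns into the B6 oxygen; ring C enters as a 2-aryl-5-methoxyresorcinol with two equivalent hydroxyls (Negishi coupling, bromination at C1 and C3), so either hydroxyl can take ring B.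

Key step: step 9

Remark on the chemistry: the target has no stereocentre; the hindered biaryl axis of 7 to 16 is carried without configuration (racemic or freely rotating) and disappears when the furan closes, so no SMILES carries stereodescriptors; 1, 3, 10 and 12 are taken as catalogue compounds.

Step 1
Reactants: 1 5-methoxybenzene-1,3-diol
Product: 2 1-methoxy-3,5-bis(methoxymethoxy)benzene
Conditions: MOMCl, iPr2NEt, CH2Cl2, 0 °C to rt
Reagents that add atoms: chloromethyl methyl ether, COCCl
Why: Williamson-type O-alkylation of both phenols should give the bis-MOM ether, whose two acetal groups later direct the lithiation of step 3.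

Step 2
Reactants: 3 1-fluoro-3,5-dimethoxybenzene
Product: 4 2-bromo-1-fluoro-3,5-dimethoxybenzene
Conditions: NBS, MeCN, 0 °C to rt
Reagents that add atoms: N-bromosuccinimide, O=C1CCC(=O)N1Br
Why: electrophilic aromatic bromination should occur para to one methoxy group and ortho to the other at the less hindered site next to fluorine, not between the two methoxy groups.

Step 3
Reactants: 2 1-methoxy-3,5-bis(methoxymethoxy)benzene; 4 2-bromo-1-fluoro-3,5-dimethoxybenzene
Product: 7 2'-fluoro-4,4',6'-trimethoxy-2,6-bis(methoxymethoxy)biphenyl, via aryllithium 5 (not isolated), via arylzinc chloride 6 (not isolated)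
Conditions: n-BuLi, THF, 0 °C; ZnCl2, 0 °C to rt; then 4, Pd2(dba)3 (2.5 mol %), RuPhos (10 mol %), THF–NMP, 70 °C
Reagents that add atoms: none
Why: directed ortho-metalation at the carbon flanked by both MOM ethers, transmetalation to zinc and Negishi cross-coupling should form the biaryl bond, a bulky dialkylbiarylphosphine on zerovalent palladium being the established system for biaryls with four ortho substituents.

Step 4
Reactants: 7 2'-fluoro-4,4',6'-trimethoxy-2,6-bis(methoxymethoxy)biphenyl
Product: 8 2'-fluoro-4,4',6'-trimethoxybiphenyl-2,6-diol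
Conditions: HCl (3 M aq.), MeOH, 50 °C
Reagents that add atoms: none
Why: acid-catalysed acetal cleavage (transacetalisation to dimethoxymethane) should free both phenols while the aryl fluoride and the methyl ethers stay untouched.

Step 5
Reactants: 8 2'-fluoro-4,4',6'-trimethoxybiphenyl-2,6-diol
Product: 9 3,5-dibromo-2'-fluoro-4,4',6'-trimethoxybiphenyl-2,6-diol
Conditions: NBS (2 equiv), MeCN, −20 to 0 °C
Reagents that add atoms: N-bromosuccinimide, O=C1CCC(=O)N1Br
Why: electrophilic bromination should take the only two free positions of the resorcinol ring (each ortho to one hydroxyl and para to the other) faster than ring D, which has no free hydroxyl, and the two hydroxyls of the product remain equivalent.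

Step 6
Reactants: 9 3,5-dibromo-2'-fluoro-4,4',6'-trimethoxybiphenyl-2,6-diol; 10 2,6-difluoro-3,5-dimethoxybenzaldehyde
Product: 11 2-[(3,5-dibromo-2'-fluoro-6-hydroxy-4,4',6'-trimethoxybiphenyl-2-yl)oxy]-6-fluoro-3,5-dimethoxybenzaldehyde
Conditions: Cs2CO3, DMSO, 70 °C (9 in slight excess)
Reagents that add atoms: none
Why: nucleophilic aromatic substitution (addition–elimination) of a fluoride ortho to the formyl group should give one mono-ether because the two hydroxyls of 9 are equivalent, and the flanking bromine and aryl group slow a second arylation.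

Step 7
Reactants: 11 2-[(3,5-dibromo-2'-fluoro-6-hydroxy-4,4',6'-trimethoxybiphenyl-2-yl)oxy]-6-fluoro-3,5-dimethoxybenzaldehyde; 12 3,5-dimethoxyphenol
Product: 13 2-[(3,5-dibromo-2'-fluoro-6-hydroxy-4,4',6'-trimethoxybiphenyl-2-yl)oxy]-6-(3,5-dimethoxyphenoxy)-3,5-dimethoxybenzaldehyde
Conditions: Cs2CO3, DMSO, 90 °C
Reagents that add atoms: none
Why: a second SNAr at the remaining fluoride ortho to the formyl group by the unhindered phenoxide of 12 should install ring A, since the hindered bromophenoxide of ring C and the unactivated fluoride of ring D should not compete at this temperature.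

Step 8
Reactants: 13 2-[(3,5-dibromo-2'-fluoro-6-hydroxy-4,4',6'-trimethoxybiphenyl-2-yl)oxy]-6-(3,5-dimethoxyphenoxy)-3,5-dimethoxybenzaldehyde
Product: 15 2-[(3,5-dibromo-2'-fluoro-6-hydroxy-4,4',6'-trimethoxybiphenyl-2-yl)oxy]-6-(3,5-dimethoxyphenoxy)-3,5-dimethoxyphenol, via aryl formate 14 (not isolated)
Conditions: mCPBA, CH2Cl2, 0 °C to rt; then K2CO3 (cat.), MeOH, rt
Reagents that add atoms: 3-chloroperoxybenzoic acid, OOC(=O)c1cccc(Cl)c1
Why: Baeyer–Villiger oxidation (Dakin-type) of an aldehyde flanked by two aryloxy groups should proceed with migration of the electron-rich aryl group, and methanolysis of the formate turns the former SNAr activator into the B6 phenol.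

Step 9
Reactants: 15 2-[(3,5-dibromo-2'-fluoro-6-hydroxy-4,4',6'-trimethoxybiphenyl-2-yl)oxy]-6-(3,5-dimethoxyphenoxy)-3,5-dimethoxyphenol
Product: 17 ring-C monobromide of the target heptamethyl ether (bromine at C3), via dibenzodioxin phenol 16 (not isolated)
Conditions: CuI (20 mol %), N,N-dimethylglycine (40 mol %), Cs2CO3, NMP (0.01 M), 110 °C, then 150 °C
Reagents that add atoms: none
Why: Deprotonation gives a bis-phenoxide; the ring B phenoxide binds the copper of CuI, and oxidative addition into the C1–Br bond followed by reductive elimination forms the O(B6)–C1 bond, which is the Ullmann ether synthesis in the intramolecular form classically used to close dibenzodioxins from 2-(2-halophenoxy)phenols. This closes the dioxin as a six-membered ring by attack of the B6 oxygen on C1 through a seven-membered copper chelate. At 150 °C the ring C phenoxide then adds to the fluorine-bearing carbon of ring D and expels fluoride (intramolecular SNAr of a 2'-fluorobiaryl-2-olate, 5-exo addition then elimination), which closes the furan as a five-membered ring. No stereocentre is formed. The step needs site selectivity between two aryl bromides and two phenoxides, and the geometry secures it: the B6 oxygen can reach only C1 because C5 carries ring D, the C4 oxygen can reach only ring D, the bromine at C3 has no oxygen within reach, and high dilution suppresses intermolecular ether formation.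

Step 10
Reactants: 17 ring-C monobromide of the target heptamethyl ether (bromine at C3)
Product: 18 heptamethyl ether of the target
Conditions: H2 (1 atm), 10% Pd/C, Et3N, EtOAc–MeOH, rt
Reagents that add atoms: none
Why: palladium-catalysed hydrogenolysis of the aryl C–Br bond should remove the bystander bromine while diaryl ethers and methyl ethers are inert.

Step 11
Reactants: 18 heptamethyl ether of the target
Product: 19 target CNP0256302.0
Conditions: BBr3 (excess), CH2Cl2, −78 °C to rt; MeOH, then H2O, under argon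
Reagents that add atoms: none
Why: Lewis acid cleavage of the seven aryl methyl ethers (bromide attack on the methyl group of the boron-complexed ether) should free all hydroxyls without breaking the diaryl ether, dioxin or furan C–O bonds.

**Compound list**

1 | 5-methoxybenzene-1,3-diol | COc1cc(O)cc(O)c1 | starting material
2 | 1-methoxy-3,5-bis(methoxymethoxy)benzene | COCOc1cc(OC)cc(OCOC)c1 | intermediate
3 | 1-fluoro-3,5-dimethoxybenzene | COc1cc(F)cc(OC)c1 | starting material
4 | 2-bromo-1-fluoro-3,5-dimethoxybenzene | COc1cc(F)c(Br)c(OC)c1 | intermediate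
5 | [4-methoxy-2,6-bis(methoxymethoxy)phenyl]lithium | COCOc1cc(OC)cc(OCOC)c1[Li] | intermediate
6 | [4-methoxy-2,6-bis(methoxymethoxy)phenyl]zinc chloride | COCOc1cc(OC)cc(OCOC)c1[Zn]Cl | intermediate
7 | 2'-fluoro-4,4',6'-trimethoxy-2,6-bis(methoxymethoxy)biphenyl | COCOc1cc(OC)cc(OCOC)c1-c1c(F)cc(OC)cc1OC | intermediate
8 | 2'-fluoro-4,4',6'-trimethoxybiphenyl-2,6-diol | Oc1cc(OC)cc(O)c1-c1c(F)cc(OC)cc1OC | intermediate
9 | 3,5-dibromo-2'-fluoro-4,4',6'-trimethoxybiphenyl-2,6-diol | Oc1c(Br)c(OC)c(Br)c(O)c1-c1c(F)cc(OC)cc1OC | intermediate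
10 | 2,6-difluoro-3,5-dimethoxybenzaldehyde | O=Cc1c(F)c(OC)cc(OC)c1F | starting material
11 | 2-[(3,5-dibromo-2'-fluoro-6-hydroxy-4,4',6'-trimethoxybiphenyl-2-yl)oxy]-6-fluoro-3,5-dimethoxybenzaldehyde | O=Cc1c(F)c(OC)cc(OC)c1Oc1c(Br)c(OC)c(Br)c(O)c1-c1c(F)cc(OC)cc1OC | intermediate
12 | 3,5-dimethoxyphenol | COc1cc(O)cc(OC)c1 | starting material
13 | 2-[(3,5-dibromo-2'-fluoro-6-hydroxy-4,4',6'-trimethoxybiphenyl-2-yl)oxy]-6-(3,5-dimethoxyphenoxy)-3,5-dimethoxybenzaldehyde | O=Cc1c(Oc2cc(OC)cc(OC)c2)c(OC)cc(OC)c1Oc1c(Br)c(OC)c(Br)c(O)c1-c1c(F)cc(OC)cc1OC | intermediate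
14 | 2-[(3,5-dibromo-2'-fluoro-6-hydroxy-4,4',6'-trimethoxybiphenyl-2-yl)oxy]-6-(3,5-dimethoxyphenoxy)-3,5-dimethoxyphenyl formate | O=COc1c(Oc2cc(OC)cc(OC)c2)c(OC)cc(OC)c1Oc1c(Br)c(OC)c(Br)c(O)c1-c1c(F)cc(OC)cc1OC | intermediate
15 | 2-[(3,5-dibromo-2'-fluoro-6-hydroxy-4,4',6'-trimethoxybiphenyl-2-yl)oxy]-6-(3,5-dimethoxyphenoxy)-3,5-dimethoxyphenol | Oc1c(Oc2cc(OC)cc(OC)c2)c(OC)cc(OC)c1Oc1c(Br)c(OC)c(Br)c(O)c1-c1c(F)cc(OC)cc1OC | intermediate
16 | 3-bromo-6-(3,5-dimethoxyphenoxy)-1-(2-fluoro-4,6-dimethoxyphenyl)-4,7,9-trimethoxydibenzo[b,e][1,4]dioxin-2-ol | COc1cc(OC)cc(Oc2c(OC)cc(OC)c3c2Oc2c(OC)c(Br)c(O)c(-c4c(F)cc(OC)cc4OC)c2O3)c1 | intermediate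
17 | ring-C monobromide of the target heptamethyl ether (dibenzodioxin fused to dibenzofuran; Br at C3 between the methoxy carbon C2 and the furan-oxygen carbon C4) | COc1cc(OC)cc(Oc2c(OC)cc(OC)c3c2Oc2c(OC)c(Br)c4oc5cc(OC)cc(OC)c5c4c2O3)c1 | intermediate
18 | heptamethyl ether of the target | COc1cc(OC)cc(Oc2c(OC)cc(OC)c3c2Oc2c(OC)cc4oc5cc(OC)cc(OC)c5c4c2O3)c1 | intermediate
19 | target CNP0256302.0 (all seven hydroxyls free) | Oc1cc(O)cc(Oc2c(O)cc(O)c3c2Oc2c(O)cc4oc5cc(O)cc(O)c5c4c2O3)c1 | target

**Step count and risks**

Total steps: 11. Longest linear sequence: 10 steps (1, 3, 4, 5, 6, 7, 8, 9, 10, 11).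

The three steps most likely to fail:

1. Step 9. What may go wrong: copper insertion into the doubly ortho-substituted, electron-rich C1–Br bond is slow, so that reductive loss of bromine or ether formation between two molecules overtakes the dioxin closure, or the fluoride displacement stalls. Fallback (the two closures are separated and the dioxin bond is made with palladium): setting out from 15, heating with Cs2CO3 in NMP at 150 °C without copper should close only the furan and give 2-[(2,4-dibromo-3,7,9-trimethoxydibenzofuran-1-yl)oxy]-6-(3,5-dimethoxyphenoxy)-3,5-dimethoxyphenol F1. Its phenol and the C–Br bond next to the ether oxygen are then joined by palladium-catalysed intramolecular aryl ether formation (Pd2(dba)3, tBuXPhos, K3PO4, toluene, 100 °C; oxidative addition to zerovalent palladium, then C–O reductive elimination), which comes back to the route at 17. The only new compound on this path is F1.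

2. Step 3. What may go wrong: transmetalation and reductive elimination between two partners that each carry two ortho substituents fail, or lithiation of 2 occurs next to the methoxy group. Fallback (the furan is made first by an intramolecular biaryl bond formation, so no hindered intermolecular coupling is needed): setting out from 1, iodination between the two hydroxyls (I2, NaHCO3, H2O–THF) should give 2-iodo-5-methoxybenzene-1,3-diol F2. Chan–Lam mono-arylation with (3,5-dimethoxyphenyl)boronic acid (Cu(OAc)2, pyridine, air, CH2Cl2) should give 3-(3,5-dimethoxyphenoxy)-2-iodo-5-methoxyphenol F3. Palladium-catalysed intramolecular direct arylation (Pd(OAc)2, PCy3·HBF4, K2CO3, DMA, 120 °C) should give 3,7,9-trimethoxydibenzofuran-1-ol F4. Bromination with NBS (2 equiv) should give 2,4-dibromo-3,7,9-trimethoxydibenzofuran-1-ol F5. SNAr with 10 should give 2-[(2,4-dibromo-3,7,9-trimethoxydibenzofuran-1-yl)oxy]-6-fluoro-3,5-dimethoxybenzaldehyde F6. SNAr with 12 should give 2-[(2,4-dibromo-3,7,9-trimethoxydibenzofuran-1-yl)oxy]-6-(3,5-dimethoxyphenoxy)-3,5-dimethoxybenzaldehyde F7. Baeyer–Villiger oxidation with mCPBA should give 2-[(2,4-dibromo-3,7,9-trimethoxydibenzofuran-1-yl)oxy]-6-(3,5-dimethoxyphenoxy)-3,5-dimethoxyphenyl formate F8. Methanolysis should give the phenol described under the fallback to step 9 as F1, and copper-catalysed closure of its dioxin ring under the conditions of step 9 comes back to the route at 17. The new compounds on this path are F2, F3, F4, F5, F6, F7 and F8.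

3. Step 6. What may go wrong: the hindered, weakly nucleophilic bromophenoxide reacts too slowly, so that double substitution or decomposition of the aldehyde competes. Fallback (ether formation before bromination): setting out from 8, SNAr with 10 (K2CO3, DMF, 50 °C) should give 2-fluoro-6-[(2'-fluoro-6-hydroxy-4,4',6'-trimethoxybiphenyl-2-yl)oxy]-3,5-dimethoxybenzaldehyde F9. Bromination with NBS (2 equiv) at both free positions of its phenol ring comes back to the route at 11. The only new compound on this path is F9.

Further compounds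
F1 | step 9 | 2-[(2,4-dibromo-3,7,9-trimethoxydibenzofuran-1-yl)oxy]-6-(3,5-dimethoxyphenoxy)-3,5-dimethoxyphenol | Oc1c(Oc2cc(OC)cc(OC)c2)c(OC)cc(OC)c1Oc1c(Br)c(OC)c(Br)c2oc3cc(OC)cc(OC)c3c12
F2 | step 3 | 2-iodo-5-methoxybenzene-1,3-diol | COc1cc(O)c(I)c(O)c1
F3 | step 3 | 3-(3,5-dimethoxyphenoxy)-2-iodo-5-methoxyphenol | COc1cc(O)c(I)c(Oc2cc(OC)cc(OC)c2)c1
F4 | step 3 | 3,7,9-trimethoxydibenzofuran-1-ol | COc1cc(O)c2c(c1)oc1cc(OC)cc(OC)c12
F5 | step 3 | 2,4-dibromo-3,7,9-trimethoxydibenzofuran-1-ol | COc1c(Br)c(O)c2c(c1Br)oc1cc(OC)cc(OC)c12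
F6 | step 3 | 2-[(2,4-dibromo-3,7,9-trimethoxydibenzofuran-1-yl)oxy]-6-fluoro-3,5-dimethoxybenzaldehyde | O=Cc1c(F)c(OC)cc(OC)c1Oc1c(Br)c(OC)c(Br)c2oc3cc(OC)cc(OC)c3c12
F7 | step 3 | 2-[(2,4-dibromo-3,7,9-trimethoxydibenzofuran-1-yl)oxy]-6-(3,5-dimethoxyphenoxy)-3,5-dimethoxybenzaldehyde | O=Cc1c(Oc2cc(OC)cc(OC)c2)c(OC)cc(OC)c1Oc1c(Br)c(OC)c(Br)c2oc3cc(OC)cc(OC)c3c12
F8 | step 3 | 2-[(2,4-dibromo-3,7,9-trimethoxydibenzofuran-1-yl)oxy]-6-(3,5-dimethoxyphenoxy)-3,5-dimethoxyphenyl formate | O=COc1c(Oc2cc(OC)cc(OC)c2)c(OC)cc(OC)c1Oc1c(Br)c(OC)c(Br)c2oc3cc(OC)cc(OC)c3c12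
F9 | step 6 | 2-fluoro-6-[(2'-fluoro-6-hydroxy-4,4',6'-trimethoxybiphenyl-2-yl)oxy]-3,5-dimethoxybenzaldehyde | O=Cc1c(F)c(OC)cc(OC)c1Oc1cc(OC)cc(O)c1-c1c(F)cc(OC)cc1OC
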